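**Retrosynthetic overview**

- The strategy rests on the seven-membered ring C1–C5–C6–C7–C8–C9–C10. Its C8=C9 alkene, the single CH2 at C7, the C5–H/C6–O pair (a masked C5=C6 alkene) and the bond between quaternary C1 (methyl) and oxygenated C10 are the cyclohepta-1,4-diene and the new sigma bond that a cis-divinylcyclopropane Cope rearrangement leaves behind.
- Late stage: C10 angelate from the C10 alcohol; C4 tertiary carbinol from a C4 ketone and an isopropyl nucleophile; C8 methyl from a C8 ester; C5–H/C6–O from hydroboration of C5=C6.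
- Core: the hydroazulene diene from a silyloxy vinylcyclopentene and a 4-silyloxy vinyldiazoacetate by rhodium-carbenoid cyclopropanation and [3,3] shift (formal [4+3]).
- Ring order: the cyclopentene is bought (3-methylcyclopentenone); the cyclopropane C6–C7–C8 is made and opened within the key step, which leaves the seven-membered ring; no ring is formed afterwards.

Key step: step 7

Numbering and faces: daucane numbering is used for all bicyclic compounds (C1 quaternary carbon with methyl, C2 and C3 methylenes, C4, C5 ring-fusion CH, C6 to C10 around the seven-membered ring); β is the face of the C1 methyl, α the opposite face.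

Assumption: the sense of induction of Rh2(S-DOSP)4 is taken by analogy with its cyclopropanation of monosubstituted alkenes; if the other cyclopropane enantiomer were favoured, Rh2(R-DOSP)4 would be used and nothing else would change.

**Route**

Step 1
Reactants: 1 3-methylcyclopent-2-en-1-one
Product: 2 2-iodo-3-methylcyclopent-2-en-1-one
Conditions: I2, pyridine, CH2Cl2, 0 °C to rt
Reagents that add atoms: iodine, [I][I]
Why: Baylis–Hillman-type α-iodination of an enone, in which pyridine adds at C3, the enolate is iodinated at C2 and pyridine is expelled, which should give the 2-iodoenone without touching the ring methyl.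

Step 2
Reactants: 2 2-iodo-3-methylcyclopent-2-en-1-one
Product: 3 (S)-2-iodo-3-methylcyclopent-2-en-1-ol
Conditions: (R)-2-methyl-CBS-oxazaborolidine [(3aR)-1-methyl-3,3-diphenyltetrahydro-1H,3H-pyrrolo[1,2-c][1,3,2]oxazaborole, 15 mol %], BH3·SMe2, THF, −20 °C; MeOH quench
Reagents that add atoms: none
Why: Corey–Bakshi–Shibata reduction, in which the iodoalkenyl arm behaves as the large substituent so that the (R)-oxazaborolidine–borane complex should deliver hydride to the face that gives the S carbinol, with 1,2-selectivity only.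

Step 3
Reactants: 3 (S)-2-iodo-3-methylcyclopent-2-en-1-ol
Product: 4 (S)-triethyl[(2-iodo-3-methylcyclopent-2-en-1-yl)oxy]silane
Conditions: Et3SiCl, imidazole, DMF, 0 °C to rt
Reagents that add atoms: chlorotriethylsilane, CC[Si](Cl)(CC)CC
Why: Standard silylation of a secondary allylic alcohol, the triethylsilyl ether being chosen because it can later be removed in the presence of a tert-butyldimethylsilyl ether.

Step 4
Reactants: 4 (S)-triethyl[(2-iodo-3-methylcyclopent-2-en-1-yl)oxy]silane; 5 tributyl(vinyl)stannane
Product: 6 (S)-triethyl[(3-methyl-2-vinylcyclopent-2-en-1-yl)oxy]silane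
Conditions: Pd2(dba)3 [tris(dibenzylideneacetone)dipalladium, zerovalent palladium, 2.5 mol %], AsPh3, CuI, NMP, 50 °C
Reagents that add atoms: none
Why: Stille cross-coupling of an alkenyl iodide, in which triphenylarsine and CuI speed up transmetallation at the hindered tetrasubstituted alkene while the carbinol centre and the silyl ether take no part.

Step 5
Reactants: 7 ethyl diazoacetate; 8 (tert-butyldimethylsilyloxy)acetaldehyde
Product: 9 ethyl 4-(tert-butyldimethylsilyloxy)-2-diazo-3-hydroxybutanoate (racemic)
Conditions: 1,8-diazabicyclo[5.4.0]undec-7-ene (DBU, 10 mol %), MeCN, 0 °C to rt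
Reagents that add atoms: none
Why: Base-catalysed aldol-type addition of the nucleophilic diazo carbon of 7 to the aldehyde, which keeps the diazo group and gives the β-hydroxy-α-diazo ester (its carbinol centre disappears in the next step, so no control is needed).

Step 6
Reactants: 9 ethyl 4-(tert-butyldimethylsilyloxy)-2-diazo-3-hydroxybutanoate
Product: 10 ethyl (E)-4-(tert-butyldimethylsilyloxy)-2-diazobut-3-enoate
Conditions: POCl3, Et3N, CH2Cl2, 0 °C; kept cold and used at once
Reagents that add atoms: none
Why: Dehydration of a β-hydroxy-α-diazo ester through its dichlorophosphate (base-induced elimination toward C4, the only carbon with β-hydrogens), expected to give the conjugated vinyldiazoacetate with the thermodynamically preferred E enol ether.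

Step 7
Reactants: 6 (S)-triethyl[(3-methyl-2-vinylcyclopent-2-en-1-yl)oxy]silane; 10 ethyl (E)-4-(tert-butyldimethylsilyloxy)-2-diazobut-3-enoate
Product: 12 hydroazulene diene ester (C8 CO2Et; C5=C6 and C8=C9 alkenes; 1β-methyl; 4β-OSiEt3; 10α-OSiMe2t-Bu), via cis-divinylcyclopropane 11 (not isolated)
Conditions: Rh2(S-DOSP)4 {dirhodium tetrakis[(S)-N-(4-dodecylbenzenesulfonyl)prolinate], divalent rhodium, 2 mol %}, hexanes, −78 °C to rt, slow addition of 10; then toluene, 80 °C
Reagents that add atoms: none
Why: Loss of N2 from 10 at the divalent rhodium catalyst gives a donor/acceptor vinylcarbenoid whose carbenoid carbon (C8) adds across the terminal vinyl group C6=C7 of 6 to give cyclopropane 11 with the ester trans and the two alkenyl groups cis; this is the known tandem cyclopropanation/Cope rearrangement of vinyldiazoacetates with dienes (formal [4+3] cycloaddition), applied here with an untested 4-silyloxy reagent. The seven-membered ring is then closed pericyclically: the cis-divinylcyclopropane undergoes a [3,3] sigmatropic shift through a boat transition state in which C6–C8 breaks while C1–C10 forms, so that the three-membered ring is consumed and the C5=C6 and C8=C9 alkenes appear. C1 and C10 are set in this shift: the chiral prolinate catalyst fixes the absolute configuration of the cyclopropane carbons C6 and C8, the cyclopropane then lies on the face of the cyclopentene opposite the C4 silyloxy group (the matched arrangement), and the boat geometry places the outward E silyloxy group trans to the inward ring methyl, giving 1β-methyl and 10α-oxygen. The step needs site selectivity for the vinyl group over the tetrasubstituted ring alkene and over the allylic C4–H, which the steric demand of the donor/acceptor carbenoid and the unhindered monosubstituted alkene should secure, and it needs the E enol ether geometry to be carried through, which the concerted shift does. Warming is included because the methyl on the cyclopentene terminus points toward the cyclopropane CH2 in the boat and raises the barrier.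

Step 8
Reactants: 12 hydroazulene diene ester
Product: 14 trans-fused C6 alcohol (C8 CO2Et; C8=C9; 5α-H; 6α-OH; 4β-OSiEt3; 10α-OSiMe2t-Bu), via C6 monoalkylborane 13 (not isolated)
Conditions: BH3·THF, THF, 0 °C; then NaBO3·4H2O, THF/H2O, rt
Reagents that add atoms: sodium perborate (oxygen at C6 of 14), [Na+].[Na+].O[B-]1(O)OO[B-](O)(O)OO1; borane–tetrahydrofuran (boron of 13 only), B.C1CCOC1
Why: Hydroboration–oxidation, in which borane should add to the electron-rich trisubstituted C5=C6 in preference to the electron-poor enoate C8=C9, with boron at the less substituted C6 and syn delivery from the α face (opposite the C1 methyl and the C4 silyloxy group), which sets C5–H α (trans ring fusion) and, after perborate oxidation with retention, C6–OH α, the mild oxidant sparing the ester.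

Step 9
Reactants: 14 trans-fused C6 alcohol
Product: 15 allylic diol (C8 CH2OH; 6α-OH; C8=C9; silyl ethers unchanged)
Conditions: i-Bu2AlH, CH2Cl2, −78 °C; aqueous potassium sodium tartrate
Reagents that add atoms: none
Why: i-Bu2AlH reduces the conjugated ester by 1,2-hydride delivery to the primary allylic alcohol (the free C6 hydroxyl only consumes one equivalent), leaving the alkene and both silyl ethers intact.

Step 10
Reactants: 15 allylic diol
Product: 16 allylic chloride (C8 CH2Cl; 6α-OH)
Conditions: N-chlorosuccinimide, Me2S, CH2Cl2, −20 to 0 °C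
Reagents that add atoms: N-chlorosuccinimide, O=C1CCC(=O)N1Cl
Why: Corey–Kim-type chlorination with the N-chlorosuccinimide–dimethyl sulfide reagent, which converts allylic alcohols into chlorides by SN2 displacement of the alkoxysulfonium group while a saturated, hindered secondary alcohol such as C6–OH is returned on work-up.

Step 11
Reactants: 16 allylic chloride
Product: 17 C8-methyl C6 alcohol (C8 CH3; C8=C9; 6α-OH; 4β-OSiEt3; 10α-OSiMe2t-Bu)
Conditions: LiEt3BH, THF, 0 °C to rt
Reagents that add atoms: none
Why: SN2 hydride displacement of the primary allylic chloride by LiEt3BH gives the C8 methyl group, and the C6 alkoxide formed in passing cannot close onto the chloromethyl carbon because the bridged ether would carry a bridgehead alkene.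

Step 12
Reactants: 17 C8-methyl C6 alcohol; 18 3,4-dimethoxybenzoyl chloride
Product: 19 C6 veratrate (6α-O-3,4-dimethoxybenzoyl; C8 CH3; 4β-OSiEt3; 10α-OSiMe2t-Bu)
Conditions: Et3N, 4-(dimethylamino)pyridine (DMAP), CH2Cl2, rt
Reagents that add atoms: none
Why: DMAP-catalysed acylation (nucleophilic catalysis) of the only free hydroxyl, the secondary C6 alcohol, with the aroyl chloride.

Step 13
Reactants: 19 C6 veratrate
Product: 20 C4 alcohol (4β-OH; 6α-veratrate; 10α-OSiMe2t-Bu)
Conditions: pyridinium p-toluenesulfonate (cat.), MeOH/CH2Cl2, 0 °C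
Reagents that add atoms: none
Why: Acid-catalysed methanolysis tells the two silyl ethers apart by size, the triethylsilyl ether at C4 being cleaved far faster than the tert-butyldimethylsilyl ether at C10, while the ester is untouched.

Step 14
Reactants: 20 C4 alcohol
Product: 21 C4 ketone (C4=O; 5α-H; 6α-veratrate; 10α-OSiMe2t-Bu)
Conditions: Dess–Martin periodinane, NaHCO3, CH2Cl2, 0 °C to rt
Reagents that add atoms: none
Why: Dess–Martin oxidation of the secondary C4 alcohol under bicarbonate buffering, neutral enough that the β-aroyloxy ketone should neither lose the veratrate by elimination nor epimerise at C5.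

Step 15
Reactants: 21 C4 ketone; 22 isopropylmagnesium chloride
Product: 23 C4 tertiary alcohol (4β-OH; 4α-isopropyl; 6α-veratrate; 10α-OSiMe2t-Bu)
Conditions: CeCl3 (anhydrous), 22, THF, −78 °C, 1 h; then 21, −78 °C; AcOH/THF quench at −78 °C
Reagents that add atoms: none
Why: Organocerium addition (isopropylcerium dichloride from 22 and CeCl3) to the ketone, in which the weakly basic, oxophilic reagent should add at −78 °C faster than it enolises the ketone or attacks the aryl ester, and by analogy with angularly methylated hydrindanones it is predicted to approach C4 from the α face, away from the C1 methyl, setting 4β-OH and 4α-isopropyl.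

Step 16
Reactants: 23 C4 tertiary alcohol
Product: 24 C4,C10-diol (4β-OH tertiary; 10α-OH; 6α-veratrate)
Conditions: HF·pyridine, pyridine, THF, 0 °C to rt
Reagents that add atoms: none
Why: Fluoride-induced cleavage of the hindered allylic silyl ether with buffered HF·pyridine, conditions that should leave the aryl ester, the tertiary alcohol and the allylic C–O bond alone.

Step 17
Reactants: 24 C4,C10-diol; 25 angelic acid [(Z)-2-methylbut-2-enoic acid]
Product: 27 target CNP0142353.1 [10α-angeloyloxy-6α-(3,4-dimethoxybenzoyloxy)dauc-8-en-4β-ol], via angelic 2,4,6-trichlorobenzoic anhydride 26 (not isolated)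
Conditions: 25, 2,4,6-trichlorobenzoyl chloride, Et3N, toluene, rt; then 24, toluene, 80 °C
Reagents that add atoms: 2,4,6-trichlorobenzoyl chloride (aroyl part of 26 only), O=C(Cl)c1c(Cl)cc(Cl)cc1Cl
Why: Yamaguchi-type mixed-anhydride esterification run without a nucleophilic catalyst, in which the secondary allylic C10 alcohol attacks the unhindered angeloyl carbonyl of 26, the tertiary C4 alcohol does not react, and the absence of DMAP and of strong base should keep the Z alkene from isomerising to the tiglate.

**Compound list**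

1 | 3-methylcyclopent-2-en-1-one | CC1=CC(=O)CC1 | starting material
2 | 2-iodo-3-methylcyclopent-2-en-1-one | CC1=C(I)C(=O)CC1 | intermediate
3 | (S)-2-iodo-3-methylcyclopent-2-en-1-ol | IC1=C(C)CC[C@@H]1O | intermediate
4 | (S)-triethyl[(2-iodo-3-methylcyclopent-2-en-1-yl)oxy]silane | IC1=C(C)CC[C@@H]1O[Si](CC)(CC)CC | intermediate
5 | tributyl(vinyl)stannane | C=C[Sn](CCCC)(CCCC)CCCC | starting material
6 | (S)-triethyl[(3-methyl-2-vinylcyclopent-2-en-1-yl)oxy]silane | C=CC1=C(C)CC[C@@H]1O[Si](CC)(CC)CC | intermediate
7 | ethyl diazoacetate | CCOC(=O)C=[N+]=[N-] | starting material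
8 | (tert-butyldimethylsilyloxy)acetaldehyde | CC(C)(C)[Si](C)(C)OCC=O | starting material
9 | ethyl 4-(tert-butyldimethylsilyloxy)-2-diazo-3-hydroxybutanoate (racemic) | CCOC(=O)C(=[N+]=[N-])C(O)CO[Si](C)(C)C(C)(C)C | intermediate
10 | ethyl (E)-4-(tert-butyldimethylsilyloxy)-2-diazobut-3-enoate | CCOC(=O)C(=[N+]=[N-])/C=C/O[Si](C)(C)C(C)(C)C | intermediate
11 | ethyl (1R,2S)-1-[(E)-2-(tert-butyldimethylsilyloxy)vinyl]-2-[(5S)-2-methyl-5-(triethylsilyloxy)cyclopent-1-en-1-yl]cyclopropane-1-carboxylate (alkenyl groups cis) | CCOC(=O)[C@]1(/C=C/O[Si](C)(C)C(C)(C)C)C[C@H]1C2=C(C)CC[C@@H]2O[Si](CC)(CC)CC | intermediate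
12 | hydroazulene diene ester (C8 CO2Et; C5=C6 and C8=C9; 1β-methyl; 4β-OSiEt3; 10α-OSiMe2t-Bu) | CC(C)(C)[Si](C)(C)O[C@@H]1C=C(C(=O)OCC)CC=C2[C@]1(C)CC[C@@H]2O[Si](CC)(CC)CC | intermediate
13 | C6 monoalkylborane (6α-BH2; 5α-H) | CC(C)(C)[Si](C)(C)O[C@@H]1C=C(C(=O)OCC)C[C@H](B)[C@@H]2[C@]1(C)CC[C@@H]2O[Si](CC)(CC)CC | intermediate
14 | trans-fused C6 alcohol (6α-OH; 5α-H; C8 CO2Et) | CC(C)(C)[Si](C)(C)O[C@@H]1C=C(C(=O)OCC)C[C@H](O)[C@@H]2[C@]1(C)CC[C@@H]2O[Si](CC)(CC)CC | intermediate
15 | allylic diol (C8 CH2OH; 6α-OH) | CC(C)(C)[Si](C)(C)O[C@@H]1C=C(CO)C[C@H](O)[C@@H]2[C@]1(C)CC[C@@H]2O[Si](CC)(CC)CC | intermediate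
16 | allylic chloride (C8 CH2Cl; 6α-OH) | CC(C)(C)[Si](C)(C)O[C@@H]1C=C(CCl)C[C@H](O)[C@@H]2[C@]1(C)CC[C@@H]2O[Si](CC)(CC)CC | intermediate
17 | C8-methyl C6 alcohol | CC(C)(C)[Si](C)(C)O[C@@H]1C=C(C)C[C@H](O)[C@@H]2[C@]1(C)CC[C@@H]2O[Si](CC)(CC)CC | intermediate
18 | 3,4-dimethoxybenzoyl chloride | COc1ccc(C(=O)Cl)cc1OC | starting material
19 | C6 veratrate (4β-OSiEt3; 10α-OSiMe2t-Bu) | CC(C)(C)[Si](C)(C)O[C@@H]1C=C(C)C[C@H](OC(=O)c2ccc(OC)c(OC)c2)[C@@H]3[C@]1(C)CC[C@@H]3O[Si](CC)(CC)CC | intermediate
20 | C4 alcohol (4β-OH; 6α-veratrate; 10α-OSiMe2t-Bu) | CC(C)(C)[Si](C)(C)O[C@@H]1C=C(C)C[C@H](OC(=O)c2ccc(OC)c(OC)c2)[C@@H]3[C@]1(C)CC[C@@H]3O | intermediate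
21 | C4 ketone | CC(C)(C)[Si](C)(C)O[C@@H]1C=C(C)C[C@H](OC(=O)c2ccc(OC)c(OC)c2)[C@@H]3[C@]1(C)CCC3=O | intermediate
22 | isopropylmagnesium chloride | CC(C)[Mg]Cl | starting material
23 | C4 tertiary alcohol (4β-OH; 4α-isopropyl; 10α-OSiMe2t-Bu) | CC(C)(C)[Si](C)(C)O[C@@H]1C=C(C)C[C@H](OC(=O)c2ccc(OC)c(OC)c2)[C@@H]3[C@]1(C)CC[C@@]3(O)C(C)C | intermediate
24 | C4,C10-diol (4β-OH; 10α-OH; 6α-veratrate) | O[C@@H]1C=C(C)C[C@H](OC(=O)c2ccc(OC)c(OC)c2)[C@@H]3[C@]1(C)CC[C@@]3(O)C(C)C | intermediate
25 | angelic acid | C/C=C(/C)C(=O)O | starting material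
26 | angelic 2,4,6-trichlorobenzoic anhydride | C/C=C(/C)C(=O)OC(=O)c1c(Cl)cc(Cl)cc1Cl | intermediate
27 | CNP0142353.1, 10α-angeloyloxy-6α-(3,4-dimethoxybenzoyloxy)dauc-8-en-4β-ol | C/C=C(/C)C(=O)O[C@@H]1C=C(C)C[C@H](OC(=O)c2ccc(OC)c(OC)c2)[C@@H]2[C@]1(C)CC[C@@]2(O)C(C)C | target

**Step count**

Total steps: 17. Longest linear sequence: 15 steps (steps 1 to 4 and 7 to 17, from 1 to 27); steps 5 and 6 form the two-step side branch to 10.

**Steps most likely to fail**

Step 7. The electron-rich diazo enol ether 10 may cyclise to a pyrazole or be attacked at its oxygen-bearing terminus before it cyclopropanates, and the cyclopropane with the inward methyl may stall instead of rearranging. The fallback sets out from 6 and returns at 12; it replaces 10 by the long-used 3-silyloxy isomer and moves the oxygen to C10 afterwards. Commercial ethyl 2-diazo-3-oxobutanoate is silylated (t-BuMe2SiOTf, Et3N, CH2Cl2, 0 °C) to ethyl 3-(tert-butyldimethylsilyloxy)-2-diazobut-3-enoate F1. With 6 and the same Rh2(S-DOSP)4 catalyst this should give the cis-divinylcyclopropane carrying a 1-silyloxyvinyl group F2 and, after the same [3,3] shift, the C9 silyl enol ether of the ring β-keto ester F3, in which C10 is still CH2. Buffered fluoride (Bu4NF, AcOH, THF, −40 °C) would free the ring β-keto ester F4. Its dianion (NaH, then n-BuLi, THF, −78 °C) reacts at C10, and 3-phenyl-2-(phenylsulfonyl)oxaziridine should hydroxylate it on the face opposite the C1 methyl to give the 10α-hydroxy β-keto ester F5. Silylation (t-BuMe2SiCl, imidazole, DMF) gives the 10α-silyloxy β-keto ester F6, and triflation at C9 (NaH, PhNTf2, THF) gives the C9 enol triflate F7. Palladium-catalysed formate reduction (Pd(OAc)2, PPh3, HCO2H, Et3N, DMF, 60 °C) then removes the triflate and gives 12.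

Step 15. Enolisation of the ketone toward C5 followed by loss of the C6 veratrate, or attack of the reagent on the aryl ester, may compete with carbonyl addition. The fallback sets out from 17 and returns at 23; it carries the C6 oxygen through the ketone stage as an ether, a far poorer leaving group that is inert to the organometal, and acylates afterwards. Compound 17 is treated with 4-methoxybenzyl trichloroacetimidate and catalytic La(OTf)3 (toluene, rt) to give the C6 4-methoxybenzyl ether F8. Pyridinium p-toluenesulfonate in MeOH removes the triethylsilyl group to give the C4 alcohol F9, and Dess–Martin oxidation gives the C4 ketone F10. Isopropylcerium addition as in step 15 gives the C4 tertiary alcohol F11, and DDQ (CH2Cl2, pH 7 buffer) cleaves the benzyl ether to give the 4,6-diol F12. Only its secondary C6 hydroxyl is acylated by 18 (Et3N, DMAP), which gives 23.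

Step 17. Isomerisation of the angeloyl unit to the E (tiglate) geometry, or incomplete acylation of the neopentyl allylic C10 alcohol, may occur under forcing conditions. The fallback sets out from 24 and returns at 27; it builds the Z alkene on the ester instead of carrying it in the acylating agent. Compound 24 is esterified at C10 with 2-[bis(2,2,2-trifluoroethoxy)phosphoryl]propanoic acid (DCC, DMAP, CH2Cl2), an acid with no alkene to isomerise, to give the C10 phosphonopropanoate F13. A Still–Gennari olefination with acetaldehyde (KN(SiMe3)2, 18-crown-6, THF, −78 °C) should then give the Z-configured 2-methylbut-2-enoate, that is 27.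

**Further compounds**

F1 | step 7 | ethyl 3-(tert-butyldimethylsilyloxy)-2-diazobut-3-enoate | CCOC(=O)C(=[N+]=[N-])C(=C)O[Si](C)(C)C(C)(C)C
F2 | step 7 | cis-divinylcyclopropane carrying a 1-silyloxyvinyl group | CCOC(=O)[C@]1(C(=C)O[Si](C)(C)C(C)(C)C)C[C@H]1C2=C(C)CC[C@@H]2O[Si](CC)(CC)CC
F3 | step 7 | C9 silyl enol ether of the ring β-keto ester (C10 CH2) | C1C(O[Si](C)(C)C(C)(C)C)=C(C(=O)OCC)CC=C2[C@]1(C)CC[C@@H]2O[Si](CC)(CC)CC
F4 | step 7 | ring β-keto ester (C9 ketone; C8 CO2Et) | C1C(=O)C(C(=O)OCC)CC=C2[C@]1(C)CC[C@@H]2O[Si](CC)(CC)CC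
F5 | step 7 | 10α-hydroxy β-keto ester | O[C@@H]1C(=O)C(C(=O)OCC)CC=C2[C@]1(C)CC[C@@H]2O[Si](CC)(CC)CC
F6 | step 7 | 10α-silyloxy β-keto ester | CC(C)(C)[Si](C)(C)O[C@@H]1C(=O)C(C(=O)OCC)CC=C2[C@]1(C)CC[C@@H]2O[Si](CC)(CC)CC
F7 | step 7 | C9 enol triflate | CC(C)(C)[Si](C)(C)O[C@@H]1C(OS(=O)(=O)C(F)(F)F)=C(C(=O)OCC)CC=C2[C@]1(C)CC[C@@H]2O[Si](CC)(CC)CC
F8 | step 15 | C6 4-methoxybenzyl ether | CC(C)(C)[Si](C)(C)O[C@@H]1C=C(C)C[C@H](OCc2ccc(OC)cc2)[C@@H]3[C@]1(C)CC[C@@H]3O[Si](CC)(CC)CC
F9 | step 15 | C4 alcohol with C6 4-methoxybenzyl ether | CC(C)(C)[Si](C)(C)O[C@@H]1C=C(C)C[C@H](OCc2ccc(OC)cc2)[C@@H]3[C@]1(C)CC[C@@H]3O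
F10 | step 15 | C4 ketone with C6 4-methoxybenzyl ether | CC(C)(C)[Si](C)(C)O[C@@H]1C=C(C)C[C@H](OCc2ccc(OC)cc2)[C@@H]3[C@]1(C)CCC3=O
F11 | step 15 | C4 tertiary alcohol with C6 4-methoxybenzyl ether | CC(C)(C)[Si](C)(C)O[C@@H]1C=C(C)C[C@H](OCc2ccc(OC)cc2)[C@@H]3[C@]1(C)CC[C@@]3(O)C(C)C
F12 | step 15 | 4,6-diol (10α-OSiMe2t-Bu) | CC(C)(C)[Si](C)(C)O[C@@H]1C=C(C)C[C@H](O)[C@@H]3[C@]1(C)CC[C@@]3(O)C(C)C
F13 | step 17 | C10 phosphonopropanoate | CC(C(=O)O[C@@H]1C=C(C)C[C@H](OC(=O)c2ccc(OC)c(OC)c2)[C@@H]3[C@]1(C)CC[C@@]3(O)C(C)C)P(=O)(OCC(F)(F)F)OCC(F)(F)F
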